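**Retrosynthetic overview**

1. Target 20 ⇒ arylboronate 18 + (E)-3-iodoprop-2-en-1-ol 19 (Suzuki bond C5–vinyl); 18 ⇒ 17 by C–H borylation at C5, the only arene C–H without an ortho neighbour; 17 ⇒ phenol 16 by O-methylation.
2. Feature the plan rests on: in the dihydrobenzofuran, C7a (carrying ring oxygen O1) lies next to oxygen-bearing C7, and C3a is bonded to C3. The benzene ring (C3a, C4, C5, C6, C7, C7a) is therefore read as a furan (C3a, C4, C5, C6, with its oxygen ending on C7) plus a two-carbon ynol ether (C7a, C7) hung on O1 of the chain C3–C2–O1.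
3. 16 ⇒ ynol ether 13: cycloisomerisation forming C3a–C7a and C6–C7. It closes the dihydrofuran ring (O1, C2, C3, C3a, C7a) and the benzene ring in one operation; the veratrole and furan rings are bought, so this is the only ring-forming step.
4. 13 ⇒ alcohol 8 + trichloroethylene 9 (dichlorovinyl ether, then elimination).
5. 8 ⇒ (E)-alkene 6 by pinene-borane syn hydroboration (sets C2 and C3 together); 6 ⇒ alkenylboronate 4 + 2-bromofuran 5; 4 ⇒ arylpropyne 3 ⇒ 4-bromoveratrole 1 + propyne 2.

Key step: step 7

Remarks on the chemistry: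
- Benzofuran numbering (O1, C2, C3, C3a, C4–C7, C7a) is used for all bicyclic compounds.
- (E)-3-Iodoprop-2-en-1-ol 19 is taken as a purchased building block.
- The pinene enantiomer in step 4 is assigned by analogy with the sense reported for 1-arylcycloalkenes and simple trisubstituted alkenes. The absolute configuration of 8 is to be confirmed (Mosher esters) before going on, and the reagent from (+)-α-pinene is used if the sense proves opposite.

**Route**

Step 1
Reactants: 1 4-bromo-1,2-dimethoxybenzene; 2 propyne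
Product: 3 1,2-dimethoxy-4-(prop-1-yn-1-yl)benzene
Conditions: propyne (ca. 1 M in THF, excess), Pd(PhCN)2Cl2 (3 mol %), [HP(t-Bu)3]BF4 (6 mol %), CuI (2 mol %), i-Pr2NH, dioxane, rt, sealed flask
Reagents that add atoms: none
Why: Sonogashira coupling, in which the bulky electron-rich phosphine lets the electron-rich aryl bromide undergo oxidative addition at room temperature so that volatile propyne stays in solution.

Step 2
Reactants: 3 1,2-dimethoxy-4-(prop-1-yn-1-yl)benzene
Product: 4 2-[(Z)-1-(3,4-dimethoxyphenyl)prop-1-en-2-yl]-4,4,5,5-tetramethyl-1,3,2-dioxaborolane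
Conditions: B2pin2 (1.1 equiv), CuCl (5 mol %), P(p-tol)3 (6 mol %), NaOt-Bu (15 mol %), MeOH (2 equiv), THF, rt
Reagents that add atoms: bis(pinacolato)diboron, CC1(C)OB(OC1(C)C)B1OC(C)(C)C(C)(C)O1
Why: CuCl-catalysed formal hydroboration of an aryl alkyl alkyne (syn borylcupration, then protonation of the C–Cu bond by methanol) places copper on the aryl-bearing carbon and boron on the methyl-bearing carbon, which gives the Z alkenylboronate with aryl and methyl cis.

Step 3
Reactants: 4 2-[(Z)-1-(3,4-dimethoxyphenyl)prop-1-en-2-yl]-4,4,5,5-tetramethyl-1,3,2-dioxaborolane; 5 2-bromofuran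
Product: 6 2-[(E)-1-(3,4-dimethoxyphenyl)prop-1-en-2-yl]furan
Conditions: Pd(dppf)Cl2 (3 mol %), K2CO3, dioxane/H2O, 70 °C
Reagents that add atoms: none
Why: Suzuki–Miyaura coupling, which transfers the alkenyl group with retention of geometry, so the furan takes the place of boron trans to the aryl group.

Step 4
Reactants: 6 2-[(E)-1-(3,4-dimethoxyphenyl)prop-1-en-2-yl]furan
Product: 8 (1S,2R)-1-(3,4-dimethoxyphenyl)-2-(furan-2-yl)propan-1-ol, via borane adduct 7 (not isolated)
Conditions: (IpcBH2)2·TMEDA [from (−)-α-pinene], BF3·OEt2, THF, rt, filter; 6, THF, −25 → 0 °C; then NaOH, H2O2, 0 °C → rt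
Reagents that add atoms: monoisopinocampheylborane from (−)-α-pinene, C[C@@H]1[C@@H](B)C[C@H]2C[C@@H]1C2(C)C (boron and the pinanyl group of 7); hydrogen peroxide, OO (the oxygen of 8)
Why: Brown asymmetric hydroboration, in which the four-centre syn addition puts boron on the less substituted CH(aryl) carbon and hydrogen on the furyl- and methyl-bearing carbon from the same face, so that the E geometry of 6 fixes the (1S*,2R*) relative configuration, the pinanyl group on boron selects the alkene face (sense assigned by analogy with 1-arylcycloalkenes), and alkaline peroxide replaces boron by oxygen with retention.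

Step 5
Reactants: 8 (1S,2R)-1-(3,4-dimethoxyphenyl)-2-(furan-2-yl)propan-1-ol; 9 trichloroethylene
Product: 11 2-[(1S,2R)-1-{[(E)-1,2-dichloroethenyl]oxy}-1-(3,4-dimethoxyphenyl)propan-2-yl]furan, via dichloroacetylene 10 (not isolated)
Conditions: KH (2 equiv), THF, 0 °C; Cl2C=CHCl (1.1 equiv), −50 °C → rt
Reagents that add atoms: none
Why: First half of the Greene ynol ether synthesis, in which KH converts trichloroethylene into dichloroacetylene 10 and the potassium alkoxide of 8 adds to it anti to give the (E)-1,2-dichlorovinyl ether, a reaction at oxygen that leaves both stereocentres untouched.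

Step 6
Reactants: 11 2-[(1S,2R)-1-{[(E)-1,2-dichloroethenyl]oxy}-1-(3,4-dimethoxyphenyl)propan-2-yl]furan
Product: 13 2-[(1S,2R)-1-(3,4-dimethoxyphenyl)-1-(ethynyloxy)propan-2-yl]furan, via lithium acetylide 12 (not isolated)
Conditions: n-BuLi (2.3 equiv), THF, −78 → −40 °C; MeOH, −78 °C; cold pH 7 work-up, solution kept at or below 0 °C and used the same day
Reagents that add atoms: n-butyllithium, [Li]CCCC (the lithium of 12; nothing from it stays in 13)
Why: Second half of the Greene ynol ether synthesis, in which two equivalents of n-BuLi take the dichlorovinyl ether by dehydrochlorination and chlorine–lithium exchange to the lithium acetylide 12 and cold protonation frees the terminal ynol ether, which is handled cold because benzylic ynol ethers rearrange and lose ketene on warming.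

Step 7
Reactants: 13 2-[(1S,2R)-1-(3,4-dimethoxyphenyl)-1-(ethynyloxy)propan-2-yl]furan
Product: 16 (2S,3S)-2-(3,4-dimethoxyphenyl)-3-methyl-2,3-dihydro-1-benzofuran-7-ol, via oxepine 14 (not isolated), via arene oxide 15 (not isolated)
Conditions: IPrAuNTf2 (5 mol %; IPr = 1,3-bis(2,6-diisopropylphenyl)imidazol-2-ylidene), 4 Å molecular sieves, dry CH2Cl2, −40 → 0 °C
Reagents that add atoms: none
Why: Proposed new method: the cationic monovalent gold centre of IPrAuNTf2 binds the ynol ether, whose ketene-oxonium character makes the oxygen-bearing alkyne carbon the electrophilic one, and the side-chain-bearing furan carbon attacks it in a 5-exo-dig closure that forms C3a–C7a and the dihydrofuran ring and gives a cyclopropyl gold carbene, which opens to a (Z)-dienal gold carbene. The aldehyde oxygen (the former furan oxygen) then adds to the carbene carbon to give oxepine 14, whose disrotatory 6π electrocyclisation to arene oxide 15 forms C6–C7 and so closes the six-membered ring; opening of the oxide at C6–O and loss of the C7 proton give the phenol. The closest known reaction type is the gold-catalysed furan–yne phenol synthesis, in which a furan is joined to a terminal alkyne through a three-atom carbon-, nitrogen- or oxygen-centred propargylic tether; an ynol ether in place of the propargyl unit has not been shown. No stereocentre is created, and C2 and C3 are spectators, so the trans (2S,3S) arrangement is carried over from 13 as long as the benzylic C2–O1 bond does not ionise. The step needs attack at the oxygen-bearing alkyne carbon, which the ynol ether polarisation and the five-membered-ring geometry of the tether secure, and hydroxyl at C7 and not C6, which follows because only C6–O cleavage of the oxide places positive charge on C7a next to O1. Dry, cold conditions and a bulky carbene complex are chosen to outrun hydration, benzyl migration and ketene loss.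

Step 8
Reactants: 16 (2S,3S)-2-(3,4-dimethoxyphenyl)-3-methyl-2,3-dihydro-1-benzofuran-7-ol
Product: 17 (2S,3S)-2-(3,4-dimethoxyphenyl)-7-methoxy-3-methyl-2,3-dihydro-1-benzofuran
Conditions: MeI, K2CO3, acetone, rt
Reagents that add atoms: iodomethane, CI
Why: Williamson O-methylation of the only acidic group, the C7 phenol, under conditions that leave the ethers and both stereocentres alone.

Step 9
Reactants: 17 (2S,3S)-2-(3,4-dimethoxyphenyl)-7-methoxy-3-methyl-2,3-dihydro-1-benzofuran
Product: 18 2-[(2S,3S)-2-(3,4-dimethoxyphenyl)-7-methoxy-3-methyl-2,3-dihydro-1-benzofuran-5-yl]-4,4,5,5-tetramethyl-1,3,2-dioxaborolane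
Conditions: B2pin2 (1.0 equiv), [Ir(OMe)(cod)]2 (1.5 mol %), dtbpy (3 mol %), THF, 60 °C
Reagents that add atoms: bis(pinacolato)diboron, CC1(C)OB(OC1(C)C)B1OC(C)(C)C(C)(C)O1
Why: Hartwig–Miyaura–Ishiyama C–H borylation, whose sterically governed selectivity points to C5–H, the only aromatic C–H of 17 with no ortho substituent (C4–H is flanked by C3a, C6–H by the methoxy group, and every C–H of the dimethoxyphenyl ring has an ortho substituent).

Step 10
Reactants: 18 2-[(2S,3S)-2-(3,4-dimethoxyphenyl)-7-methoxy-3-methyl-2,3-dihydro-1-benzofuran-5-yl]-4,4,5,5-tetramethyl-1,3,2-dioxaborolane; 19 (E)-3-iodoprop-2-en-1-ol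
Product: 20 (2E)-3-[(2S,3S)-2-(3,4-dimethoxyphenyl)-7-methoxy-3-methyl-2,3-dihydro-1-benzofuran-5-yl]prop-2-en-1-ol
Conditions: Pd(dppf)Cl2 (5 mol %), K2CO3, dioxane/H2O, 60 °C
Reagents that add atoms: none
Why: Suzuki–Miyaura coupling of the arylboronate with the alkenyl iodide, which retains the E geometry of 19 and tolerates the free allylic alcohol.

**Compound list**

1 | 4-bromo-1,2-dimethoxybenzene | COc1ccc(Br)cc1OC | starting material
2 | propyne | CC#C | starting material
3 | 1,2-dimethoxy-4-(prop-1-yn-1-yl)benzene | CC#Cc1ccc(OC)c(OC)c1 | intermediate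
4 | 2-[(Z)-1-(3,4-dimethoxyphenyl)prop-1-en-2-yl]-4,4,5,5-tetramethyl-1,3,2-dioxaborolane | COc1ccc(/C=C(\C)B2OC(C)(C)C(C)(C)O2)cc1OC | intermediate
5 | 2-bromofuran | Brc1ccco1 | starting material
6 | 2-[(E)-1-(3,4-dimethoxyphenyl)prop-1-en-2-yl]furan | COc1ccc(/C=C(\C)c2ccco2)cc1OC | intermediate
7 | B-isopinocampheyl-B-[(1S,2R)-1-(3,4-dimethoxyphenyl)-2-(furan-2-yl)propyl]borane (pinanyl group from (−)-α-pinene; drawn as monomer) | C[C@@H]1[C@@H](B[C@H](c2ccc(OC)c(OC)c2)[C@@H](C)c2ccco2)C[C@H]2C[C@@H]1C2(C)C | intermediate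
8 | (1S,2R)-1-(3,4-dimethoxyphenyl)-2-(furan-2-yl)propan-1-ol | COc1ccc([C@H]([C@@H](C)c2ccco2)O)cc1OC | intermediate
9 | trichloroethylene | ClC=C(Cl)Cl | starting material
10 | dichloroacetylene | ClC#CCl | intermediate
11 | 2-[(1S,2R)-1-{[(E)-1,2-dichloroethenyl]oxy}-1-(3,4-dimethoxyphenyl)propan-2-yl]furan | COc1ccc([C@H]([C@@H](C)c2ccco2)O/C(Cl)=C\Cl)cc1OC | intermediate
12 | lithium 2-{[(1S,2R)-1-(3,4-dimethoxyphenyl)-2-(furan-2-yl)propyl]oxy}ethynide | COc1ccc([C@H]([C@@H](C)c2ccco2)OC#C[Li])cc1OC | intermediate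
13 | 2-[(1S,2R)-1-(3,4-dimethoxyphenyl)-1-(ethynyloxy)propan-2-yl]furan | COc1ccc([C@H]([C@@H](C)c2ccco2)OC#C)cc1OC | intermediate
14 | oxepine valence tautomer: the (2S,3S)-2-(3,4-dimethoxyphenyl)-3-methyl-2,3-dihydrofuran ring fused through C3a–C7a to an oxepine whose oxygen bridges C6 and C7 | COc1ccc([C@H]2OC3=COC=CC=C3[C@@H]2C)cc1OC | intermediate
15 | (2S,3S)-2-(3,4-dimethoxyphenyl)-3-methyl-2,3-dihydro-1-benzofuran 6,7-oxide (6,7-epoxy-6,7-dihydro compound; either face of the cis-fused epoxide) | COc1ccc([C@H]2OC3=C(C=CC4OC34)[C@@H]2C)cc1OC | intermediate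
16 | (2S,3S)-2-(3,4-dimethoxyphenyl)-3-methyl-2,3-dihydro-1-benzofuran-7-ol | COc1ccc([C@H]2Oc3c(O)cccc3[C@@H]2C)cc1OC | intermediate
17 | (2S,3S)-2-(3,4-dimethoxyphenyl)-7-methoxy-3-methyl-2,3-dihydro-1-benzofuran | COc1ccc([C@H]2Oc3c(OC)cccc3[C@@H]2C)cc1OC | intermediate
18 | 2-[(2S,3S)-2-(3,4-dimethoxyphenyl)-7-methoxy-3-methyl-2,3-dihydro-1-benzofuran-5-yl]-4,4,5,5-tetramethyl-1,3,2-dioxaborolane | COc1ccc([C@H]2Oc3c(OC)cc(B4OC(C)(C)C(C)(C)O4)cc3[C@@H]2C)cc1OC | intermediate
19 | (E)-3-iodoprop-2-en-1-ol | OC/C=C/I | starting material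
20 | (2E)-3-[(2S,3S)-2-(3,4-dimethoxyphenyl)-7-methoxy-3-methyl-2,3-dihydro-1-benzofuran-5-yl]prop-2-en-1-ol | COc1ccc([C@H]2Oc3c(OC)cc(/C=C/CO)cc3[C@@H]2C)cc1OC | target

**Step count and risks**

Total steps: 10. Longest linear sequence: 10 steps (1 → 3 → 4 → 6 → 8 → 11 → 13 → 16 → 17 → 18 → 20).

Steps most likely to fail:

1. Step 7 (proposed new method). What may go wrong: ionisation of the benzylic C2–O1 bond in the gold-activated ynol ether (benzyl migration, ketene loss or epimerisation at C2), hydration of the ynol ether by traces of water, or attack through a furan carbon other than the substituted one, so that no phenol forms. The fallback uses known chemistry, sets out from alkenylboronate 4 and comes back at methyl ether 17; the benzene ring is bought instead of made. 2-Bromo-6-methoxyphenol is protected with MOMCl and i-Pr2NEt as 1-bromo-3-methoxy-2-(methoxymethoxy)benzene F1. Suzuki coupling of 4 with F1 (Pd(OAc)2, SPhos, K3PO4, toluene/H2O) should give 1,2-dimethoxy-4-{(E)-2-[3-methoxy-2-(methoxymethoxy)phenyl]prop-1-en-1-yl}benzene F2. Hydroboration with the same IpcBH2 should give the B-isopinocampheyl borane adduct F3, which is oxidised without isolation (NaOH, H2O2) to (1S,2S)-1-(3,4-dimethoxyphenyl)-2-[3-methoxy-2-(methoxymethoxy)phenyl]propan-1-ol F4. HCl in MeOH removes the MOM group to give 2-[(1S,2S)-1-(3,4-dimethoxyphenyl)-1-hydroxypropan-2-yl]-6-methoxyphenol F5. Catalytic TsOH in CH2Cl2 then closes the dihydrofuran ring: the phenol captures the dimethoxybenzyl cation trans to the C3 methyl group, which should give 17.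

2. Step 6. What may go wrong: loss of the terminal ynol ether during work-up and handling, by hydration on acidic surfaces, sigmatropic shift of the electron-rich benzyl group, or retro-ene extrusion of ketene. The fallback sets out from dichlorovinyl ether 11 and comes back at 13. The acetylide 12 is quenched with Me3SiCl instead of methanol to give 2-[(1S,2R)-1-(3,4-dimethoxyphenyl)-1-{[(trimethylsilyl)ethynyl]oxy}propan-2-yl]furan F6, an internal ynol ether that should tolerate filtration through basic alumina and cold storage. K2CO3 in MeOH at 0 °C removes the silyl group shortly before step 7, and the cold, dried solution of 13 is used at once.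

3. Step 4. What may go wrong: poor facial selectivity of the pinene borane on this diaryl-type trisubstituted alkene, or induction in the sense opposite to that assigned by analogy. The fallback sets out from alkene 6 and comes back at 8, replacing reagent control by a classical resolution. BH3·SMe2 in THF, then NaOH and H2O2, should give the syn-addition product as the racemate (1RS,2SR)-1-(3,4-dimethoxyphenyl)-2-(furan-2-yl)propan-1-ol F7. Acylation with (1S)-(−)-camphanic chloride (pyridine, DMAP) gives two diastereomers: (1S,2R)-1-(3,4-dimethoxyphenyl)-2-(furan-2-yl)propyl (1S,4R)-camphanate F8 and (1R,2S)-1-(3,4-dimethoxyphenyl)-2-(furan-2-yl)propyl (1S,4R)-camphanate F9. These are separated by crystallisation or chromatography, and K2CO3 in MeOH releases 8 from F8.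

**Further compounds**

F1 | step 7 | 1-bromo-3-methoxy-2-(methoxymethoxy)benzene | COCOc1c(Br)cccc1OC
F2 | step 7 | 1,2-dimethoxy-4-{(E)-2-[3-methoxy-2-(methoxymethoxy)phenyl]prop-1-en-1-yl}benzene | COc1ccc(/C=C(\C)c2cccc(OC)c2OCOC)cc1OC
F3 | step 7 | B-isopinocampheyl borane adduct of F2, boron on the dimethoxybenzyl carbon (pinanyl group from (−)-α-pinene) | C[C@@H]1[C@@H](B[C@H](c2ccc(OC)c(OC)c2)[C@@H](C)c2cccc(OC)c2OCOC)C[C@H]2C[C@@H]1C2(C)C
F4 | step 7 | (1S,2S)-1-(3,4-dimethoxyphenyl)-2-[3-methoxy-2-(methoxymethoxy)phenyl]propan-1-ol | COc1ccc([C@H]([C@@H](C)c2cccc(OC)c2OCOC)O)cc1OC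
F5 | step 7 | 2-[(1S,2S)-1-(3,4-dimethoxyphenyl)-1-hydroxypropan-2-yl]-6-methoxyphenol | COc1ccc([C@H]([C@@H](C)c2cccc(OC)c2O)O)cc1OC
F6 | step 6 | 2-[(1S,2R)-1-(3,4-dimethoxyphenyl)-1-{[(trimethylsilyl)ethynyl]oxy}propan-2-yl]furan | COc1ccc([C@H]([C@@H](C)c2ccco2)OC#C[Si](C)(C)C)cc1OC
F7 | step 4 | (1RS,2SR)-1-(3,4-dimethoxyphenyl)-2-(furan-2-yl)propan-1-ol, racemate | COc1ccc([C@H]([C@@H](C)c2ccco2)O)cc1OC.COc1ccc([C@@H]([C@H](C)c2ccco2)O)cc1OC
F8 | step 4 | (1S,2R)-1-(3,4-dimethoxyphenyl)-2-(furan-2-yl)propyl (1S,4R)-4,7,7-trimethyl-3-oxo-2-oxabicyclo[2.2.1]heptane-1-carboxylate | COc1ccc([C@H]([C@@H](C)c2ccco2)OC(=O)[C@@]23CC[C@@](C)(C(=O)O2)C3(C)C)cc1OC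
F9 | step 4 | (1R,2S)-1-(3,4-dimethoxyphenyl)-2-(furan-2-yl)propyl (1S,4R)-4,7,7-trimethyl-3-oxo-2-oxabicyclo[2.2.1]heptane-1-carboxylate | COc1ccc([C@@H]([C@H](C)c2ccco2)OC(=O)[C@@]23CC[C@@](C)(C(=O)O2)C3(C)C)cc1OC
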